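**Retrosynthetic overview**

1. Cembrane numbering is used: C1 carries the isopropyl group and the ring oxygen, C2=C3, C4 (CH3, OH), C6 (C=O), C8 (CH3), C11 (OAc), C12 (CH3, ring oxygen). The oxolane O–C1–C14–C13–C12 sits inside the 14-membered carbocycle C1–C14.
2. Enabling feature: C12 is a fully substituted ether carbon that carries a methyl group and lies next to the C11 carbinol carbon. CH3–C12–O–C1 is therefore the Markovnikov hydroalkoxylation product of an exocyclic C12=CH2 alkene by the C1 hydroxyl, and opening the oxolane this way leaves an all-carbon 14-membered ring with an allylic alcohol C11(OH)–C12(=CH2).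
3. Key disconnection C11–C12: intramolecular Ni/Cr alkenyl–aldehyde addition, with C12 as the methyl-ketone carbon of the seco-chain (as its enol triflate) and C11 as an aldehyde carbon.
4. Seco-chain: (R)-terpinen-4-ol gives C1–C3, C12–C14, the isopropyl group and the C12 methyl carbon (ozonolysis); a propionate ylide gives C4, C5 and the C4 methyl; (S)-citronellal gives C6–C11 with C8. They are linked by Wittig olefination, Sharpless epoxidation (C4), selenoxide transposition (E-C2=C3, C4–OH) and dithiane–epoxide coupling (C5–C6).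
5. Ring order: first the 14-membered carbocycle (step 13), last the oxolane (step 16), whose closure relays C1 to C12.

Key step: step 13

Assumption: commercial (R)-(−)-terpinen-4-ol and (S)-(−)-citronellal are taken as enantiomerically pure, and L* in step 13 means the antipode of the oxazoline–sulfonamide ligand that gives the 11R carbinol, fixed by a small test with both antipodes.

**Route**

Step 1
Reactants: 1 (R)-(−)-terpinen-4-ol
Product: 2 triethyl{[(1R)-4-methyl-1-(propan-2-yl)cyclohex-3-en-1-yl]oxy}silane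
Conditions: Et3SiOTf (1.3 equiv), 2,6-lutidine (2 equiv), CH2Cl2, 0 °C
Reagents that add atoms: triethylsilyl trifluoromethanesulfonate, CC[Si](CC)(CC)OS(=O)(=O)C(F)(F)F
Why: O-silylation of the hindered tertiary alcohol with the silyl triflate (silyl ether formation) should be clean and masks the C1 hydroxyl, so that the later β-oxy aldehyde and γ-oxy ketone cannot undergo retro-aldol cleavage or hemiketal formation; no stereocentre is touched.

Step 2
Reactants: 2 triethylsilyl ether of terpinen-4-ol; 3 ethyl 2-(triphenylphosphoranylidene)propanoate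
Product: 6 ethyl (2E,5R)-2-methyl-8-oxo-5-(propan-2-yl)-5-[(triethylsilyl)oxy]non-2-enoate, via ozonide 4 (not isolated), via keto aldehyde 5 (not isolated)
Conditions: O3, CH2Cl2, −78 °C; PPh3 (1.1 equiv), −78 °C → rt; then 3 (1.3 equiv), rt
Reagents that add atoms: ozone, [O-][O+]=O
Why: ozonolysis cleaves the only alkene to the keto aldehyde, and the stabilised ylide then reacts only with the aldehyde (Wittig olefination) to give the E-trisubstituted enoate, so C3–C4 is made without isolating the β-silyloxy aldehyde; no new stereocentre.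

Step 3
Reactants: 6 keto enoate
Product: 7 (2E,5R)-2-methyl-5-(propan-2-yl)-5-[(triethylsilyl)oxy]non-2-ene-1,8-diol (both C8 epimers)
Conditions: i-Bu2AlH (5 equiv), CH2Cl2, −78 → 0 °C; aq. Rochelle salt
Reagents that add atoms: none
Why: diisobutylaluminium hydride reduces the enoate by 1,2-addition to the allylic alcohol needed for the directed epoxidation and, deliberately, the methyl ketone to an epimeric carbinol that is returned to the ketone in step 9, which saves a ketone protecting group.

Step 4
Reactants: 7 allylic alcohol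
Product: 8 [(2R,3R)-3-{(2R)-5-hydroxy-2-(propan-2-yl)-2-[(triethylsilyl)oxy]hexyl}-2-methyloxiran-2-yl]methanol
Conditions: Ti(OiPr)4 (0.2 equiv), D-(−)-diethyl tartrate (0.24 equiv), t-BuOOH (2 equiv), 4 Å MS, CH2Cl2, −20 °C
Reagents that add atoms: tert-butyl hydroperoxide, CC(C)(C)OO
Why: Sharpless asymmetric epoxidation of the E-2-methyl allylic alcohol with the D-(−)-tartrate should deliver oxygen to the face that gives the (2R,3R)-epoxy alcohol (reagent control, the C1 centre being remote), which fixes the future C4 carbinol centre.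

Step 5
Reactants: 8 epoxy alcohol
Product: 11 (2S,3E,5S)-2-methyl-5-(propan-2-yl)-5-[(triethylsilyl)oxy]non-3-ene-1,2,8-triol, via selenide 9 (not isolated), via selenoxide 10 (not isolated)
Conditions: (PhSe)2 (0.6 equiv), NaBH4 (1.3 equiv), EtOH, rt → 60 °C; then THF, 30% H2O2, 0 °C → rt
Reagents that add atoms: none
Why: phenylselenide opens the epoxide by SN2 attack at the less substituted carbon (C3), and oxidation to the selenoxide triggers a syn-elimination that can only go towards C2 because C4 has no hydrogen (epoxide-to-allylic-alcohol transposition), which should give the E-C2=C3 alkene with the C4–O bond and its configuration untouched.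

Step 6
Reactants: 11 ene triol
Product: 13 (5S,6E)-7-[(2S)-2-methyloxiran-2-yl]-5-(propan-2-yl)-5-[(triethylsilyl)oxy]hept-6-en-2-ol, via tosylate 12 (not isolated)
Conditions: TsCl (1.1 equiv), Et3N (1.5 equiv), Bu2SnO (2 mol %), CH2Cl2, 0 °C → rt; then K2CO3, MeOH, rt
Reagents that add atoms: none
Why: tin-catalysed sulfonylation of the 1,2-diol is selective for the primary hydroxyl, and base then closes the 2,2-disubstituted oxirane by intramolecular Williamson displacement by the C4 alkoxide, so C4 keeps its oxygen and configuration.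

Step 7
Reactants: 14 (S)-(−)-citronellal
Product: 15 2-[(2S)-2,6-dimethylhept-5-en-1-yl]-1,3-dithiane
Conditions: HS(CH2)3SH (1.1 equiv), BF3·OEt2 (10 mol %), CH2Cl2, −40 °C
Reagents that add atoms: propane-1,3-dithiol, SCCCS
Why: Lewis-acid thioacetalisation converts the aldehyde into the dithiane (acyl-anion precursor for C6) at low temperature, where the competing carbonyl-ene cyclisation of citronellal is slow; the C8 centre is not affected.

Step 8
Reactants: 13 vinyl epoxide; 15 dithiane
Product: 17 (5S,6E,8R)-9-{2-[(2S)-2,6-dimethylhept-5-en-1-yl]-1,3-dithian-2-yl}-8-methyl-5-(propan-2-yl)-5-[(triethylsilyl)oxy]non-6-ene-2,8-diol, via lithiated dithiane 16 (not isolated)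
Conditions: 15 (2.3 equiv), t-BuLi (2.3 equiv), THF/HMPA (9:1), −78 °C; then 13, −78 → −20 °C; aq. NH4Cl
Reagents that add atoms: none
Why: Corey–Seebach umpolung, in which the lithiated dithiane opens the terminal epoxide at its CH2 carbon (C5) by SN2, forms C5–C6 and releases the C4 tertiary alcohol; conjugate opening at C2 is blocked by the quaternary C1, and one equivalent of the anion is spent on the C12 hydroxyl.

Step 9
Reactants: 17 dithiane diol
Product: 18 (5S,6E,8R)-9-{2-[(2S)-2,6-dimethylhept-5-en-1-yl]-1,3-dithian-2-yl}-8-hydroxy-8-methyl-5-(propan-2-yl)-5-[(triethylsilyl)oxy]non-6-en-2-one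
Conditions: Dess–Martin periodinane (1.3 equiv), NaHCO3, CH2Cl2, 0 °C → rt
Reagents that add atoms: none
Why: Dess–Martin oxidation returns the secondary C12 carbinol to the methyl ketone and removes the epimer mixture, leaving the tertiary alcohol, the dithiane and the alkenes untouched.

Step 10
Reactants: 18 methyl ketone
Product: 20 (5S,6E,8R)-9-{2-[(2S)-2,6-dimethylhept-5-en-1-yl]-1,3-dithian-2-yl}-8-hydroxy-8-methyl-5-(propan-2-yl)-5-[(triethylsilyl)oxy]nona-1,6-dien-2-yl trifluoromethanesulfonate, via dipotassium enolate 19 (not isolated)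
Conditions: KHMDS (2.3 equiv), THF, −78 °C; then PhNTf2 (1.2 equiv), −78 → −30 °C; aq. NH4Cl
Reagents that add atoms: N-phenylbis(trifluoromethanesulfonimide), O=S(=O)(N(c1ccccc1)S(=O)(=O)C(F)(F)F)C(F)(F)F
Why: the bulky amide base deprotonates the methyl ketone kinetically on the methyl side (after the C4 hydroxyl), and O-sulfonylation of the enolate gives the 1,1-disubstituted enol triflate that turns the ketone carbon C12 into a latent nucleophile; the dithiane has no acidic hydrogen.

Step 11
Reactants: 20 dithiane enol triflate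
Product: 21 (5S,6E,8R,12S)-8-hydroxy-8,12,16-trimethyl-10-oxo-5-(propan-2-yl)-5-[(triethylsilyl)oxy]heptadeca-1,6,15-trien-2-yl trifluoromethanesulfonate
Conditions: MeI (20 equiv), CaCO3 (10 equiv), MeCN/H2O (9:1), 40 °C
Reagents that add atoms: water, O
Why: S-methylation of the dithiane and hydrolysis of the sulfonium intermediates under buffered neutral conditions (alkylative dethioacetalisation) should free the C6 ketone without touching the enol triflate, the silyl ether or the β-hydroxy ketone that is formed.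

Step 12
Reactants: 21 trienyl triflate
Product: 23 (5S,6E,8R,12S)-8-hydroxy-8,12-dimethyl-10,15-dioxo-5-(propan-2-yl)-5-[(triethylsilyl)oxy]pentadeca-1,6-dien-2-yl trifluoromethanesulfonate, via diol 22 (not isolated)
Conditions: OsO4 (2 mol %), NaIO4 (4 equiv), 2,6-lutidine (2 equiv), 1,4-dioxane/H2O (3:1), rt
Reagents that add atoms: osmium tetroxide, O=[Os](=O)(=O)=O; sodium periodate, [Na+].[O-]I(=O)(=O)=O
Why: Lemieux–Johnson cleavage (catalytic osmylation, periodate glycol cleavage) should select the electron-rich unhindered trisubstituted alkene over the enol triflate and over the C2=C3 alkene, which is flanked by two fully substituted carbons, and gives the C11 aldehyde with loss of acetone.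

Step 13
Reactants: 23 aldehyde enol triflate
Product: 25 (1S,2E,4R,8S,11R)-4,11-dihydroxy-4,8-dimethyl-12-methylidene-1-(propan-2-yl)-1-[(triethylsilyl)oxy]cyclotetradec-2-en-6-one, via alkenylchromium 24 (not isolated)
Conditions: CrCl2 (8 equiv), L* (8.8 equiv; N-[2-(4-isopropyl-4,5-dihydro-1,3-oxazol-2-yl)-6-methylphenyl]methanesulfonamide), Et3N (8.8 equiv), NiCl2 (0.4 equiv), THF, rt; 23 added over 12 h (final 2 mM)
Reagents that add atoms: none
Why: Zerovalent nickel (formed from NiCl2 by CrCl2) inserts into the C12–OTf bond, the alkenyl group passes to trivalent chromium, and alkenylchromium 24 adds to the C11 aldehyde; hydrolysis of the chromium alkoxide gives 25. The closest known reaction type is the intramolecular Nozaki–Hiyama–Kishi coupling of alkenyl triflates or iodides with aldehydes, used for 12- to 16-membered carbocycles, including its variant with chiral oxazoline–sulfonamide ligands on chromium. One ring is closed, the 14-membered carbocycle, by a 14-exo-trig addition to the aldehyde in which C12 stays sp2 as an exocyclic methylene. The one new stereocentre, C11 (R), is set by the chiral ligand on chromium (reagent control), because the resident centres C8, C4 and C1 are too remote to bias the aldehyde face. The step needs chemoselectivity for the aldehyde over the C6 ketone and tolerance of the free C4 hydroxyl, both inherent to alkenylchromium reagents, and ring closure over oligomerisation, which is secured by slow addition at high dilution and helped by the E-C2=C3 alkene and the two fully substituted carbons C1 and C4 that restrict the chain. The C11(OH)–C12(=CH2) unit it forms is exactly the substrate for the later C1–O–C12 oxolane closure, so the oxygen functions at both ends of the new bond follow from this one event.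

Step 14
Reactants: 25 macrocyclic allylic alcohol
Product: 26 (1S,2E,4R,8S,11R)-4-hydroxy-4,8-dimethyl-12-methylidene-6-oxo-1-(propan-2-yl)-1-[(triethylsilyl)oxy]cyclotetradec-2-en-11-yl acetate
Conditions: Ac2O (3 equiv), pyridine, DMAP (10 mol %), CH2Cl2, 0 °C → rt
Reagents that add atoms: acetic anhydride, CC(=O)OC(C)=O
Why: acylation under nucleophilic catalysis esterifies only the secondary allylic C11 hydroxyl, the tertiary C4 hydroxyl being unreactive under these conditions; the configuration at C11 is retained.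

Step 15
Reactants: 26 silyl ether acetate
Product: 27 (1S,2E,4R,8S,11R)-1,4-dihydroxy-4,8-dimethyl-12-methylidene-6-oxo-1-(propan-2-yl)cyclotetradec-2-en-11-yl acetate
Conditions: HF·pyridine, pyridine, THF, 0 °C → rt
Reagents that add atoms: none
Why: fluoride-mediated desilylation frees the C1 tertiary hydroxyl, and the buffered reagent should leave the allylic acetate, the β-hydroxy ketone and the tertiary allylic alcohol intact.

Step 16
Reactants: 27 dihydroxy acetate
Product: 28 (1S,2E,4R,8S,11R,12S)-1,12-epoxy-4-hydroxy-4,8,12-trimethyl-6-oxo-1-(propan-2-yl)cyclotetradec-2-en-11-yl acetate (CNP0131678.1)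
Conditions: Co(salen) (5 mol %; salen = N,N′-bis(3,5-di-tert-butylsalicylidene)-1,2-cyclohexanediaminate), N-fluoro-2,4,6-trimethylpyridinium triflate (2 equiv), (Me2SiH)2O (2 equiv), PhCF3, 0 °C → rt
Reagents that add atoms: none
Why: hydrogen-atom transfer from a cobalt hydride to the 1,1-disubstituted C12=CH2 alkene gives the tertiary C12 radical, which after oxidation at cobalt is captured by the C1 hydroxyl in a 5-exo closure (Mukaiyama-type hydrogen-atom-transfer Markovnikov hydroalkoxylation); the hindered C2=C3 alkene is not attacked, and C12 (S) follows from C1 because the oxolane can span the 14-membered ring only with C2 and C11 cis, the trans isomer having to place the C12 methyl or the C1 isopropyl group inside the ring.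

**Compound list**

1 | (R)-(−)-terpinen-4-ol, (1R)-4-methyl-1-(propan-2-yl)cyclohex-3-en-1-ol | CC1=CC[C@@](O)(C(C)C)CC1 | starting material
2 | triethyl{[(1R)-4-methyl-1-(propan-2-yl)cyclohex-3-en-1-yl]oxy}silane | CC1=CC[C@@](O[Si](CC)(CC)CC)(C(C)C)CC1 | intermediate
3 | ethyl 2-(triphenylphosphoranylidene)propanoate | CCOC(=O)C(C)=P(c1ccccc1)(c1ccccc1)c1ccccc1 | starting material
4 | ozonide of 2, 1-methyl-4-(propan-2-yl)-4-[(triethylsilyl)oxy]-7,8,9-trioxabicyclo[4.2.1]nonane (silyloxy carbon as in 2, ozonide centres undefined) | CC12CC[C@](O[Si](CC)(CC)CC)(C(C)C)CC(O1)OO2 | intermediate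
5 | (3R)-6-oxo-3-(propan-2-yl)-3-[(triethylsilyl)oxy]heptanal | O=CC[C@@](O[Si](CC)(CC)CC)(C(C)C)CCC(C)=O | intermediate
6 | ethyl (2E,5R)-2-methyl-8-oxo-5-(propan-2-yl)-5-[(triethylsilyl)oxy]non-2-enoate | CCOC(=O)/C(C)=C/C[C@@](O[Si](CC)(CC)CC)(C(C)C)CCC(C)=O | intermediate
7 | (2E,5R)-2-methyl-5-(propan-2-yl)-5-[(triethylsilyl)oxy]non-2-ene-1,8-diol (both C8 epimers) | OC/C(C)=C/C[C@@](O[Si](CC)(CC)CC)(C(C)C)CCC(C)O | intermediate
8 | [(2R,3R)-3-{(2R)-5-hydroxy-2-(propan-2-yl)-2-[(triethylsilyl)oxy]hexyl}-2-methyloxiran-2-yl]methanol (both carbinol epimers) | OC[C@@]1(C)O[C@@H]1C[C@@](O[Si](CC)(CC)CC)(C(C)C)CCC(C)O | intermediate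
9 | (2R,3S,5R)-2-methyl-3-(phenylselanyl)-5-(propan-2-yl)-5-[(triethylsilyl)oxy]nonane-1,2,8-triol | OC[C@@](C)(O)[C@@H]([Se]c1ccccc1)C[C@@](O[Si](CC)(CC)CC)(C(C)C)CCC(C)O | intermediate
10 | selenoxide of 9 (selenium centre undefined) | OC[C@@](C)(O)[C@@H]([Se](=O)c1ccccc1)C[C@@](O[Si](CC)(CC)CC)(C(C)C)CCC(C)O | intermediate
11 | (2S,3E,5S)-2-methyl-5-(propan-2-yl)-5-[(triethylsilyl)oxy]non-3-ene-1,2,8-triol | OC[C@@](C)(O)/C=C/[C@@](O[Si](CC)(CC)CC)(C(C)C)CCC(C)O | intermediate
12 | 1-O-(4-methylbenzenesulfonyl) derivative of 11 | Cc1ccc(cc1)S(=O)(=O)OC[C@@](C)(O)/C=C/[C@@](O[Si](CC)(CC)CC)(C(C)C)CCC(C)O | intermediate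
13 | (5S,6E)-7-[(2S)-2-methyloxiran-2-yl]-5-(propan-2-yl)-5-[(triethylsilyl)oxy]hept-6-en-2-ol | C1O[C@@]1(C)/C=C/[C@@](O[Si](CC)(CC)CC)(C(C)C)CCC(C)O | intermediate
14 | (S)-(−)-citronellal, (3S)-3,7-dimethyloct-6-enal | O=CC[C@@H](C)CCC=C(C)C | starting material
15 | 2-[(2S)-2,6-dimethylhept-5-en-1-yl]-1,3-dithiane | CC(C)=CCC[C@H](C)CC1SCCCS1 | intermediate
16 | 2-lithio derivative of 15 | CC(C)=CCC[C@H](C)CC1([Li])SCCCS1 | intermediate
17 | (5S,6E,8R)-9-{2-[(2S)-2,6-dimethylhept-5-en-1-yl]-1,3-dithian-2-yl}-8-methyl-5-(propan-2-yl)-5-[(triethylsilyl)oxy]non-6-ene-2,8-diol | CC(C)=CCC[C@H](C)CC1(C[C@@](C)(O)/C=C/[C@@](O[Si](CC)(CC)CC)(C(C)C)CCC(C)O)SCCCS1 | intermediate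
18 | (5S,6E,8R)-9-{2-[(2S)-2,6-dimethylhept-5-en-1-yl]-1,3-dithian-2-yl}-8-hydroxy-8-methyl-5-(propan-2-yl)-5-[(triethylsilyl)oxy]non-6-en-2-one | CC(C)=CCC[C@H](C)CC1(C[C@@](C)(O)/C=C/[C@@](O[Si](CC)(CC)CC)(C(C)C)CCC(C)=O)SCCCS1 | intermediate
19 | dipotassium alkoxide enolate of 18 (enolate on the methyl side) | CC(C)=CCC[C@H](C)CC1(C[C@@](C)([O-])/C=C/[C@@](O[Si](CC)(CC)CC)(C(C)C)CCC(=C)[O-])SCCCS1.[K+].[K+] | intermediate
20 | (5S,6E,8R)-9-{2-[(2S)-2,6-dimethylhept-5-en-1-yl]-1,3-dithian-2-yl}-8-hydroxy-8-methyl-5-(propan-2-yl)-5-[(triethylsilyl)oxy]nona-1,6-dien-2-yl trifluoromethanesulfonate | CC(C)=CCC[C@H](C)CC1(C[C@@](C)(O)/C=C/[C@@](O[Si](CC)(CC)CC)(C(C)C)CCC(=C)OS(=O)(=O)C(F)(F)F)SCCCS1 | intermediate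
21 | (5S,6E,8R,12S)-8-hydroxy-8,12,16-trimethyl-10-oxo-5-(propan-2-yl)-5-[(triethylsilyl)oxy]heptadeca-1,6,15-trien-2-yl trifluoromethanesulfonate | CC(C)=CCC[C@H](C)CC(=O)C[C@@](C)(O)/C=C/[C@@](O[Si](CC)(CC)CC)(C(C)C)CCC(=C)OS(=O)(=O)C(F)(F)F | intermediate
22 | 15,16-diol of 21 (C15 undefined) | CC(C)(O)C(O)CC[C@H](C)CC(=O)C[C@@](C)(O)/C=C/[C@@](O[Si](CC)(CC)CC)(C(C)C)CCC(=C)OS(=O)(=O)C(F)(F)F | intermediate
23 | (5S,6E,8R,12S)-8-hydroxy-8,12-dimethyl-10,15-dioxo-5-(propan-2-yl)-5-[(triethylsilyl)oxy]pentadeca-1,6-dien-2-yl trifluoromethanesulfonate | O=CCC[C@H](C)CC(=O)C[C@@](C)(O)/C=C/[C@@](O[Si](CC)(CC)CC)(C(C)C)CCC(=C)OS(=O)(=O)C(F)(F)F | intermediate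
24 | dichloro(alkenyl)chromium derived from 23 (chromium on C12 in place of the triflate) | O=CCC[C@H](C)CC(=O)C[C@@](C)(O)/C=C/[C@@](O[Si](CC)(CC)CC)(C(C)C)CCC(=C)[Cr](Cl)Cl | intermediate
25 | (1S,2E,4R,8S,11R)-4,11-dihydroxy-4,8-dimethyl-12-methylidene-1-(propan-2-yl)-1-[(triethylsilyl)oxy]cyclotetradec-2-en-6-one (cembrane numbering) | O[C@@H]1CC[C@H](C)CC(=O)C[C@@](C)(O)/C=C/[C@@](O[Si](CC)(CC)CC)(C(C)C)CCC1=C | intermediate
26 | (1S,2E,4R,8S,11R)-4-hydroxy-4,8-dimethyl-12-methylidene-6-oxo-1-(propan-2-yl)-1-[(triethylsilyl)oxy]cyclotetradec-2-en-11-yl acetate | CC(=O)O[C@@H]1CC[C@H](C)CC(=O)C[C@@](C)(O)/C=C/[C@@](O[Si](CC)(CC)CC)(C(C)C)CCC1=C | intermediate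
27 | (1S,2E,4R,8S,11R)-1,4-dihydroxy-4,8-dimethyl-12-methylidene-6-oxo-1-(propan-2-yl)cyclotetradec-2-en-11-yl acetate | CC(=O)O[C@@H]1CC[C@H](C)CC(=O)C[C@@](C)(O)/C=C/[C@@](O)(C(C)C)CCC1=C | intermediate
28 | (1S,2E,4R,8S,11R,12S)-1,12-epoxy-4-hydroxy-4,8,12-trimethyl-6-oxo-1-(propan-2-yl)cyclotetradec-2-en-11-yl acetate, CNP0131678.1 | CC(=O)O[C@@H]1CC[C@H](C)CC(=O)C[C@@](C)(O)/C=C/[C@@]2(C(C)C)CC[C@]1(C)O2 | target

**Step count and risks**

Total step count: 16. Longest linear sequence: 15 steps (from 1 through steps 1–6 and 8–16); step 7 is the one-step side branch from 14.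

Steps most likely to fail:

1. Step 13. The ring-closing addition may show poor facial selectivity at the C11 aldehyde, because the conformational demands of the forming 14-membered ring can override the ligand. The fallback sets out from 23: ring closure without the chiral ligand (CrCl2, catalytic NiCl2, DMF, 2 mM) should give 25 together with its C11 epimer F1. After separation 25 follows step 14, and 11-epi-25 F1 is converted directly into 26 by Mitsunobu esterification with acetic acid (PPh3, diisopropyl azodicarboxylate, AcOH, toluene, 0 °C), which inverts C11, so both epimers converge. The route is rejoined at 26.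

2. Step 16. The radical-to-cation crossover at C12 may stall next to the electron-withdrawing acetoxy carbon, so that simple hydrogenation of the alkene or elimination competes with C–O bond formation. The fallback sets out from 27: iodoetherification (I2, NaHCO3, MeCN, 0 °C), by 5-exo attack of the C1 hydroxyl on the iodonium ion at C12, should give the 12-iodomethyl oxolane F2. Radical deiodination (Bu3SnH, AIBN, toluene, 80 °C) then turns CH2I into the C12 methyl group and gives 28.

3. Step 12. Over-oxidation (osmylation of the C2=C3 alkene or of the enol triflate) or aldol closure of the 1,6-keto aldehyde in the aqueous oxidising medium may erode the aldehyde. The fallback sets out from 21: mCPBA (1.05 equiv, NaHCO3, CH2Cl2, −20 °C) should epoxidise only the electron-rich trisubstituted alkene to the 15,16-epoxide F3, and periodic acid (H5IO6, THF/H2O, 0 °C) cleaves this epoxide to aldehyde 23 and acetone. The route is rejoined at 23.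

**Further compounds**

F1 | step 13 | C11 epimer of 25, (1S,2E,4R,8S,11S)-4,11-dihydroxy-4,8-dimethyl-12-methylidene-1-(propan-2-yl)-1-[(triethylsilyl)oxy]cyclotetradec-2-en-6-one | O[C@H]1CC[C@H](C)CC(=O)C[C@@](C)(O)/C=C/[C@@](O[Si](CC)(CC)CC)(C(C)C)CCC1=C
F2 | step 16 | 12-(iodomethyl) analogue of 28 (CH2I in place of the C12 methyl group, all centres as in 28) | CC(=O)O[C@@H]1CC[C@H](C)CC(=O)C[C@@](C)(O)/C=C/[C@@]2(C(C)C)CC[C@]1(CI)O2
F3 | step 12 | 15,16-epoxide of 21 (C15 undefined) | CC1(C)OC1CC[C@H](C)CC(=O)C[C@@](C)(O)/C=C/[C@@](O[Si](CC)(CC)CC)(C(C)C)CCC(=C)OS(=O)(=O)C(F)(F)F
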